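The numbers in the tables come from a simulation for substances that don't exist; noise was put on by code.

Tuesday's flask holds twice the starting material of Friday's, yet its target forms at 0.0387 mM/s against 0.0285 mM/s.

| setting | Friday's | Tuesday's | flask |
|---|---|---|---|
| starting material | 24 mM | 48 mM | 24 mM |
| gas | 1.9 mM (held) | 1.9 mM (held) | 1.9 mM (held) |
| enzyme | 2.4 µM | 2.4 µM | 2.4 µM |
| remark | the very flask that is asked about, followed so far | run made earlier |  |

Friday's run (percent of the starting material charged)

| time / s | target / % | starting material / % |
|---|---|---|
| 10.0 | 0.6 | 99.6 |
| 20.0 | 1.2 | 98.3 |
| 40.0 | 3.2 | 96.6 |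
| 60.0 | 5.9 | 94.1 |
| 80.0 | 8.1 | 92.6 |
| 120 | 12.7 | 87.5 |

Tuesday's run (percent of the starting material charged)

| time / min | target / % | starting material / % |
|---|---|---|
| 0.667 | 2.5 | 97.3 |
| 1.33 | 5.6 | 94.3 |
| 2.00 | 9.0 | 91.2 |
| 3.00 | 14.5 | 86.4 |
| 4.00 | 18.5 | 81.7 |

(each reading ± 0.3 percentage points)

* factor on the rate of making target when 30% of the starting material are converted if enzyme is charged twice over
* factor on the rate when 30% of the starting material are converted if enzyme is charged at 25 µM instead

- what was read earlier has a scatter of 0.3 percentage points, one standard deviation
- at the start none of the gas is in solution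
- no earlier run changes the charge of enzyme; that part of a forecast is a guess

I build Friday's flask up one process at a time. With the enzyme step alone, rate follows the charge of enzyme, so the factors are 2 and 10.4. No run tests that proportionality; it is my guess.

Now I add gas. Friday's straight stretch, extended back, reaches zero at a lag of 13.1 s, which I read as gas entering solution. I take the lag as the reciprocal of the transfer and reaction constants added. With d the share by which gas in solution stands below c_gas, the balance gives:

d(1 − d) = r τ / c_gas = 0.196, so d = 0.267

I take this small root because Tuesday's rate stands above Friday's.

Last comes the loss of starting material: at 30% conversion I scale the reaction constant to what remains, assuming first order.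

D = d/(1 − d) × 70.0% = 0.255

This D is the gas number, the constant at which reaction removes gas in solution over the constant at which transfer restores it. Scaling enzyme by f gives the rule:

factor = f(1 + D)/(1 + fD)

So I commit to 1.66 and 3.57, which in powers of ten is 0.553 decades of rate for 1.02 of enzyme.

The forecast gives 1.65 and 3.4, “approaching the transfer ceiling” at the larger charge, both a little below mine.

The flask gives 1.75 and 4.40.

    starting material + enzyme ⇌ starting complex (K = 9.50 /M, k = 6.30 × 10⁵ /M/s)
    second substrate + starting complex ⇌ ternary complex (K = 510 /M, k = 1.70 × 10⁵ /M/s)
    ternary complex → enzyme + target (k = 120 /s)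
    gas ⇌ second substrate, rate k4*(csat - [second substrate]) (kL = 0.0800 /s)

In Friday's flask second substrate is made 1.01 times as fast as it is used at 2.36 min, and it stands at 1.59 mM after 3.00 min and 1.64 mM after 6.00 min, either side of the 4.94 min of 30% conversion, so the gas number there is 0.195 and 0.162, less than my 0.255. Their mean, 0.178, put into the rule for the flask charged with 25 µM, gives 4.30, and that flask's factor is 4.40.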